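**Retrosynthetic overview**

1. C15 comes last, by Wittig methylenation of a C14 α-hydroxy aldehyde; C11–C14, C16 and the C13 carbinol come from (R)-citramalic acid as an acetonide aldehyde.
2. H9 is set by hydroxyl-directed hydrogenation of a C9=C11 alkene, the C8 carbinol (C17) by methyl addition to an exocyclic enone, and C9–C11 by Mukaiyama aldol condensation of the cycloadduct's silyl enol ether.
3. Rings A and B are closed together from an open-chain trienal by a catalyst-controlled intramolecular Diels–Alder reaction that forms C5–C10 and C6–C7; the activating formyl group on C6 is then removed by decarbonylation.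
4. Enabling feature: ring B (C5–C6–C7–C8–C9–C10) carries oxygen on C8, so C7=C8(OSi)–C9=C10 is a 2-silyloxy diene and C5=C6 its dienophile; ring A shares the C5–C10 bond and its C1–C2–C3–C4 chain is the four-atom tether from C10 to C5 (a 1,7,9-decatriene).
5. The trienal comes from methyl 3,3-dimethylpent-4-enoate by organocatalytic α-bromination (C3–Br), propargylation, Negishi carboalumination/acylation (E-C9=C10, C20) and cross-metathesis (enal); ring order: A and B at the same time, no other ring.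

Key step: step 8

Remark on numbering: atoms are numbered as in the labdane skeleton (ring A C1–C5 and C10, ring B C5–C10, side chain C11–C16, C17 on C8, C18 and C19 on C4, C20 on C10); CIP descriptors change between compounds only where priorities change.

Assumption: the (S)-configured oxazaborolidinium ion of step 8 is taken to expose the Re face of C5 of the s-trans enal (formyl C–H···O binding model); if the sense is the opposite one, the (R)-catalyst is used with no other change.

**Route**

Step 1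
Reactants: 1 methyl 3,3-dimethylpent-4-enoate
Product: 2 3,3-dimethylpent-4-enal
Conditions: i-Bu2AlH (1.05 equiv), CH2Cl2, −78 °C; aq. potassium sodium tartrate
Reagents that add atoms: none
Why: Low-temperature i-Bu2AlH reduction of the ester stops at the aldehyde because the tetrahedral aluminium alkoxide survives until work-up (partial ester reduction).

Step 2
Reactants: 2 3,3-dimethylpent-4-enal
Product: 4 (S)-2-bromo-3,3-dimethylpent-4-en-1-ol, via (S)-2-bromo-3,3-dimethylpent-4-enal 3 (not isolated)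
Conditions: (S)-2-{bis[3,5-bis(trifluoromethyl)phenyl][(trimethylsilyl)oxy]methyl}pyrrolidine (20 mol%), 4,4-dibromo-2,6-di-tert-butylcyclohexa-2,5-dien-1-one, PhCO2H (20 mol%), H2O, CH2Cl2/pentane, −40 °C; then NaBH4, MeOH, −40 → 0 °C
Reagents that add atoms: 4,4-dibromo-2,6-di-tert-butylcyclohexa-2,5-dien-1-one (O=C1C(C(C)(C)C)=CC(Br)(Br)C=C1C(C)(C)C)
Why: Enamine catalysis (organocatalytic α-bromination of aldehydes): the anti E-enamine of 2 is brominated on the face opposite the bulky diaryl(silyloxy)methyl group of the (S)-catalyst, which creates the C3 stereocentre as (S) in 3 (the later 3R centre of the target), and reduction in the same flask removes the configurationally labile α-bromo aldehyde.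

Step 3
Reactants: 4 (S)-2-bromo-3,3-dimethylpent-4-en-1-ol
Product: 5 (S)-2-bromo-3,3-dimethylpent-4-en-1-yl trifluoromethanesulfonate
Conditions: Tf2O, 2,6-lutidine, CH2Cl2, −78 °C
Reagents that add atoms: trifluoromethanesulfonic anhydride (O=S(=O)(OS(=O)(=O)C(F)(F)F)C(F)(F)F)
Why: O-Sulfonylation of the primary alcohol with triflic anhydride and a hindered pyridine base (triflate formation) does not touch the stereocentre and gives an electrophile reactive enough for displacement at a β-branched carbon.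

Step 4
Reactants: 5 (S)-2-bromo-3,3-dimethylpent-4-en-1-yl trifluoromethanesulfonate, 6 trimethyl(prop-1-yn-1-yl)silane
Product: 8 (5R)-5-bromo-6,6-dimethyloct-7-en-1-yne, via [(5R)-5-bromo-6,6-dimethyloct-7-en-1-yn-1-yl]trimethylsilane 7 (not isolated)
Conditions: 6, n-BuLi, THF, −78 → −20 °C; 5, −78 → −30 °C; then MeOH, K2CO3, rt
Reagents that add atoms: none
Why: SN2 alkylation of the primary triflate with 3-(trimethylsilyl)propargyllithium (propargylation of an alkyl sulfonate) forms C1–C2 far faster than any reaction at the neopentyl-type secondary bromide, and basic methanolysis then removes the alkynyl silyl group.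

Step 5
Reactants: 8 (5R)-5-bromo-6,6-dimethyloct-7-en-1-yne
Product: 10 (3E,7R)-7-bromo-4,8,8-trimethyldeca-3,9-dien-2-one, via [(1E,5R)-5-bromo-2,6,6-trimethylocta-1,7-dien-1-yl]dimethylalumane 9 (not isolated)
Conditions: Me3Al (2.5 equiv), Cp2ZrCl2 (20 mol%), H2O (1 equiv), CH2Cl2, −20 °C; volatiles removed; AcCl, Pd(PPh3)4 (5 mol%), THF, 0 °C → rt
Reagents that add atoms: trimethylaluminium (C[Al](C)C); acetyl chloride (CC(Cl)=O)
Why: Negishi zirconium-catalysed methylalumination adds methyl (C20) and aluminium syn across the terminal alkyne with methyl on the internal carbon, and palladium-catalysed acylation of the alkenylalane proceeds with retention, so the chain ends up trans to the acetyl group in the E enone.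

Step 6
Reactants: 10 (3E,7R)-7-bromo-4,8,8-trimethyldeca-3,9-dien-2-one, 11 (E)-but-2-enal
Product: 12 (2E,5R,8E)-5-bromo-4,4,8-trimethyl-10-oxoundeca-2,8-dienal
Conditions: 11 (5 equiv), second-generation Hoveyda–Grubbs catalyst (5 mol%), CH2Cl2, 40 °C
Reagents that add atoms: none
Why: Olefin cross-metathesis between the hindered terminal vinyl group and an excess of the enal partner should give the E enal while the trisubstituted enone alkene stays out of the catalytic cycle.

Step 7
Reactants: 12 (2E,5R,8E)-5-bromo-4,4,8-trimethyl-10-oxoundeca-2,8-dienal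
Product: 13 (2E,5R,8E)-5-bromo-4,4,8-trimethyl-10-{[tri(propan-2-yl)silyl]oxy}undeca-2,8,10-trienal
Conditions: i-Pr3SiOTf, Et3N, CH2Cl2, −78 → 0 °C
Reagents that add atoms: tri(propan-2-yl)silyl trifluoromethanesulfonate (CC(C)[Si](C(C)C)(C(C)C)OS(=O)(=O)C(F)(F)F)
Why: Soft enolisation with a silyl triflate and triethylamine removes a proton from the α′-methyl group of the enone (kinetic site) and gives the cross-conjugated 2-silyloxy-1,3-diene, while the enal has no enolisable position.

Step 8
Reactants: 13 (2E,5R,8E)-5-bromo-4,4,8-trimethyl-10-{[tri(propan-2-yl)silyl]oxy}undeca-2,8,10-trienal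
Product: 14 (1R,4aR,7R,8aS)-7-bromo-4a,8,8-trimethyl-3-{[tri(propan-2-yl)silyl]oxy}-1,2,4a,5,6,7,8,8a-octahydronaphthalene-1-carbaldehyde
Conditions: (S)-3,3-diphenyl-1-(2-methylphenyl)tetrahydro-1H,3H-pyrrolo[1,2-c][1,3,2]oxazaborole (20 mol%), Tf2NH (18 mol%), CH2Cl2 (0.01 M), −78 → −20 °C
Reagents that add atoms: none
Why: The triflimide-activated oxazaborolidinium ion binds the formyl oxygen of the s-trans enal and lowers its LUMO, and the tethered 2-silyloxy diene then adds in one concerted but asynchronous [4+2] event in which C5–C10 bonding runs ahead of C6–C7 bonding. The closest known reaction type is the chiral oxazaborolidinium-catalysed intramolecular Diels–Alder reaction of (E)-trienals (the same catalysts are used intermolecularly with 2-silyloxy dienes), a type 1 cyclisation of a 1,7,9-decatriene. Ring B is closed as the cyclohexene of the [4+2] cycloaddition (both new bonds lie in it), and ring A is closed in the same event as the fused six-membered carbocycle because its C1–C4 chain is the tether that joins the diene terminus C10 to the dienophile carbon C5. The endo transition state (formyl under the diene, tether chair-like, the chain outside and C20 inside on the E-configured C9=C10) makes H5 and C20 trans and creates the quaternary C10, the E geometry of C5=C6 fixes C6 (erased in step 9), and the catalyst sets the absolute sense by directing C10 to the Re face of C5. The existing 3R centre is matched, because bromine then sits equatorial in the chair-like tether and ends up cis to C20 as in the target. The step needs endo over exo and catalyst over substrate facial selectivity, which the defined E geometries of both alkenes, the four-atom tether (it fixes the regiochemistry) and the only weak bias of the remote C–Br centre secure, while high dilution at low temperature keeps intermolecular Mukaiyama-type addition to the activated aldehyde down.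

Step 9
Reactants: 14 (1R,4aR,7R,8aS)-7-bromo-4a,8,8-trimethyl-3-{[tri(propan-2-yl)silyl]oxy}-1,2,4a,5,6,7,8,8a-octahydronaphthalene-1-carbaldehyde
Product: 15 {[(4aS,6R,8aR)-6-bromo-5,5,8a-trimethyl-3,4,4a,5,6,7,8,8a-octahydronaphthalen-2-yl]oxy}tri(propan-2-yl)silane
Conditions: RhCl(PPh3)3 (1.2 equiv), PhCN, 130 °C
Reagents that add atoms: none
Why: Tsuji–Wilkinson decarbonylation (formyl C–H oxidative addition, CO extrusion, C–H reductive elimination) replaces the formyl group on C6 by hydrogen under neutral conditions that should leave the silyl enol ether and the secondary bromide intact.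

Step 10
Reactants: 16 (R)-citramalic acid [(2R)-2-hydroxy-2-methylbutanedioic acid]
Product: 17 (2R)-2-methylbutane-1,2,4-triol
Conditions: BH3·SMe2, B(OMe)3, THF, 0 °C → rt; MeOH
Reagents that add atoms: none
Why: Borane reduces both carboxyl groups to primary alcohols (carboxylic acid reduction) without affecting the tertiary carbinol stereocentre.

Step 11
Reactants: 17 (2R)-2-methylbutane-1,2,4-triol
Product: 18 2-[(4R)-2,2,4-trimethyl-1,3-dioxolan-4-yl]ethan-1-ol
Conditions: 2,2-dimethoxypropane, acetone, TsOH (catalytic), rt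
Reagents that add atoms: 2,2-dimethoxypropane (COC(C)(C)OC)
Why: Acid-catalysed acetalisation under thermodynamic control gives the five-membered 1,3-dioxolane across the 1,2-diol and not the six-membered acetal, which leaves only the C11 hydroxyl free.

Step 12
Reactants: 18 2-[(4R)-2,2,4-trimethyl-1,3-dioxolan-4-yl]ethan-1-ol
Product: 19 [(4R)-2,2,4-trimethyl-1,3-dioxolan-4-yl]acetaldehyde
Conditions: Dess–Martin periodinane, NaHCO3, CH2Cl2, 0 °C → rt
Reagents that add atoms: none
Why: Dess–Martin oxidation of the primary alcohol under buffered conditions gives the aldehyde, whose only stereocentre is quaternary and cannot epimerise.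

Step 13
Reactants: 15 {[(4aS,6R,8aR)-6-bromo-5,5,8a-trimethyl-3,4,4a,5,6,7,8,8a-octahydronaphthalen-2-yl]oxy}tri(propan-2-yl)silane, 19 [(4R)-2,2,4-trimethyl-1,3-dioxolan-4-yl]acetaldehyde
Product: 20 (1S,4aS,6R,8aR)-6-bromo-1-{1-hydroxy-2-[(4R)-2,2,4-trimethyl-1,3-dioxolan-4-yl]ethyl}-5,5,8a-trimethyloctahydronaphthalen-2(1H)-one (mixture of C11 epimers)
Conditions: BF3·OEt2 (1.2 equiv), CH2Cl2, −78 °C
Reagents that add atoms: none
Why: Mukaiyama aldol addition: the silyl enol ether installed by the cycloaddition reacts regiospecifically at C9 (not C7) with the BF3-activated aldehyde from the face opposite the axial C10 methyl group, and the C9 and C11 configurations formed here are erased in step 14.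

Step 14
Reactants: 20 (1S,4aS,6R,8aR)-6-bromo-1-{1-hydroxy-2-[(4R)-2,2,4-trimethyl-1,3-dioxolan-4-yl]ethyl}-5,5,8a-trimethyloctahydronaphthalen-2(1H)-one
Product: 22 (1Z,4aS,6R,8aR)-6-bromo-5,5,8a-trimethyl-1-{2-[(4R)-2,2,4-trimethyl-1,3-dioxolan-4-yl]ethylidene}octahydronaphthalen-2(1H)-one, via aldol mesylate 21 (not isolated)
Conditions: MsCl, Et3N, CH2Cl2, 0 °C; then DBU, rt
Reagents that add atoms: none
Why: Mesylation of the β-hydroxy ketone and E1cB elimination complete an aldol condensation to the exocyclic enone, expected as the Z isomer because the E isomer would press C12 against the quaternary C10, although either isomer serves.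

Step 15
Reactants: 22 (1Z,4aS,6R,8aR)-6-bromo-5,5,8a-trimethyl-1-{2-[(4R)-2,2,4-trimethyl-1,3-dioxolan-4-yl]ethylidene}octahydronaphthalen-2(1H)-one
Product: 23 (1Z,2R,4aS,6R,8aR)-6-bromo-2,5,5,8a-tetramethyl-1-{2-[(4R)-2,2,4-trimethyl-1,3-dioxolan-4-yl]ethylidene}decahydronaphthalen-2-ol
Conditions: MeLi, CeCl3 (anhydrous), THF, −78 °C
Reagents that add atoms: methyllithium ([Li]C)
Why: 1,2-Addition of the organocerium reagent to the enone should occur from the equatorial direction because the axial path to C8 is blocked by the syn-axial C10 methyl group, which places the new hydroxyl axial and cis to C20 (8R).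

Step 16
Reactants: 23 (1Z,2R,4aS,6R,8aR)-6-bromo-2,5,5,8a-tetramethyl-1-{2-[(4R)-2,2,4-trimethyl-1,3-dioxolan-4-yl]ethylidene}decahydronaphthalen-2-ol
Product: 24 (1R,2R,4aS,6R,8aR)-6-bromo-2,5,5,8a-tetramethyl-1-{2-[(4R)-2,2,4-trimethyl-1,3-dioxolan-4-yl]ethyl}decahydronaphthalen-2-ol
Conditions: [Ir(cod)(PCy3)(py)]PF6 (10 mol%), H2 (1 atm), CH2Cl2, rt
Reagents that add atoms: none
Why: Hydroxyl-directed homogeneous hydrogenation: iridium bound to the C8 hydroxyl delivers hydrogen to the same face of the C9=C11 alkene, so H9 ends up cis to the hydroxyl and the side chain trans to it (9R), a centre that can no longer epimerise.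

Step 17
Reactants: 24 (1R,2R,4aS,6R,8aR)-6-bromo-2,5,5,8a-tetramethyl-1-{2-[(4R)-2,2,4-trimethyl-1,3-dioxolan-4-yl]ethyl}decahydronaphthalen-2-ol
Product: 25 (2R)-4-[(1R,2R,4aS,6R,8aR)-6-bromo-2-hydroxy-2,5,5,8a-tetramethyldecahydronaphthalen-1-yl]-2-methylbutane-1,2-diol
Conditions: AcOH/THF/H2O (3:1:1), 40 °C
Reagents that add atoms: none
Why: Mild aqueous acid hydrolyses the isopropylidene acetal without ionising the tertiary alcohols.

Step 18
Reactants: 25 (2R)-4-[(1R,2R,4aS,6R,8aR)-6-bromo-2-hydroxy-2,5,5,8a-tetramethyldecahydronaphthalen-1-yl]-2-methylbutane-1,2-diol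
Product: 26 (2R)-4-[(1R,2R,4aS,6R,8aR)-6-bromo-2-hydroxy-2,5,5,8a-tetramethyldecahydronaphthalen-1-yl]-2-hydroxy-2-methylbutanal
Conditions: SO3·pyridine, DMSO, i-Pr2NEt, CH2Cl2, 0 °C
Reagents that add atoms: none
Why: Parikh–Doering oxidation converts only the primary alcohol into the α-hydroxy aldehyde and avoids the glycol cleavage that hypervalent iodine oxidants can cause.

Step 19
Reactants: 26 (2R)-4-[(1R,2R,4aS,6R,8aR)-6-bromo-2-hydroxy-2,5,5,8a-tetramethyldecahydronaphthalen-1-yl]-2-hydroxy-2-methylbutanal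
Product: 27 (1R,2R,4aS,6R,8aR)-6-bromo-1-[(3R)-3-hydroxy-3-methylpent-4-en-1-yl]-2,5,5,8a-tetramethyldecahydronaphthalen-2-ol (CNP0150870.1)
Conditions: Ph3PCH3Br (4 equiv), KN(SiMe3)2, THF, 0 °C; then 26, 0 °C → rt
Reagents that add atoms: methyltriphenylphosphonium bromide (C[P+](c1ccccc1)(c1ccccc1)c1ccccc1.[Br-])
Why: Wittig methylenation of the non-enolisable α-hydroxy aldehyde with an excess of salt-free ylide adds C15 and leaves the C13 stereocentre untouched.

**Compound list**

1 | methyl 3,3-dimethylpent-4-enoate | COC(=O)CC(C)(C)C=C | starting material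
2 | 3,3-dimethylpent-4-enal | O=CCC(C)(C)C=C | intermediate
3 | (S)-2-bromo-3,3-dimethylpent-4-enal | O=C[C@@H](Br)C(C)(C)C=C | intermediate
4 | (S)-2-bromo-3,3-dimethylpent-4-en-1-ol | OC[C@@H](Br)C(C)(C)C=C | intermediate
5 | (S)-2-bromo-3,3-dimethylpent-4-en-1-yl trifluoromethanesulfonate | FC(F)(F)S(=O)(=O)OC[C@@H](Br)C(C)(C)C=C | intermediate
6 | trimethyl(prop-1-yn-1-yl)silane | CC#C[Si](C)(C)C | starting material
7 | [(5R)-5-bromo-6,6-dimethyloct-7-en-1-yn-1-yl]trimethylsilane | C[Si](C)(C)C#CCC[C@@H](Br)C(C)(C)C=C | intermediate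
8 | (5R)-5-bromo-6,6-dimethyloct-7-en-1-yne | C#CCC[C@@H](Br)C(C)(C)C=C | intermediate
9 | [(1E,5R)-5-bromo-2,6,6-trimethylocta-1,7-dien-1-yl]dimethylalumane | C[Al](C)/C=C(\C)CC[C@@H](Br)C(C)(C)C=C | intermediate
10 | (3E,7R)-7-bromo-4,8,8-trimethyldeca-3,9-dien-2-one | CC(=O)/C=C(\C)CC[C@@H](Br)C(C)(C)C=C | intermediate
11 | (E)-but-2-enal | C/C=C/C=O | starting material
12 | (2E,5R,8E)-5-bromo-4,4,8-trimethyl-10-oxoundeca-2,8-dienal | O=C/C=C/C(C)(C)[C@H](Br)CC/C(C)=C/C(C)=O | intermediate
13 | (2E,5R,8E)-5-bromo-4,4,8-trimethyl-10-{[tri(propan-2-yl)silyl]oxy}undeca-2,8,10-trienal | O=C/C=C/C(C)(C)[C@H](Br)CC/C(C)=C/C(=C)O[Si](C(C)C)(C(C)C)C(C)C | intermediate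
14 | (1R,4aR,7R,8aS)-7-bromo-4a,8,8-trimethyl-3-{[tri(propan-2-yl)silyl]oxy}-1,2,4a,5,6,7,8,8a-octahydronaphthalene-1-carbaldehyde | CC(C)[Si](C(C)C)(C(C)C)OC1=C[C@]2(C)CC[C@@H](Br)C(C)(C)[C@H]2[C@H](C=O)C1 | intermediate
15 | {[(4aS,6R,8aR)-6-bromo-5,5,8a-trimethyl-3,4,4a,5,6,7,8,8a-octahydronaphthalen-2-yl]oxy}tri(propan-2-yl)silane | CC(C)[Si](C(C)C)(C(C)C)OC1=C[C@]2(C)CC[C@@H](Br)C(C)(C)[C@H]2CC1 | intermediate
16 | (R)-citramalic acid, (2R)-2-hydroxy-2-methylbutanedioic acid | OC(=O)[C@](C)(O)CC(=O)O | starting material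
17 | (2R)-2-methylbutane-1,2,4-triol | OC[C@](C)(O)CCO | intermediate
18 | 2-[(4R)-2,2,4-trimethyl-1,3-dioxolan-4-yl]ethan-1-ol | CC1(C)OC[C@](C)(O1)CCO | intermediate
19 | [(4R)-2,2,4-trimethyl-1,3-dioxolan-4-yl]acetaldehyde | CC1(C)OC[C@](C)(O1)CC=O | intermediate
20 | (1S,4aS,6R,8aR)-6-bromo-1-{1-hydroxy-2-[(4R)-2,2,4-trimethyl-1,3-dioxolan-4-yl]ethyl}-5,5,8a-trimethyloctahydronaphthalen-2(1H)-one (C11 epimers) | CC1(C)OC[C@](C)(O1)CC(O)[C@@H]2[C@]3(C)CC[C@@H](Br)C(C)(C)[C@H]3CCC2=O | intermediate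
21 | 1-[(1S,4aS,6R,8aR)-6-bromo-5,5,8a-trimethyl-2-oxodecahydronaphthalen-1-yl]-2-[(4R)-2,2,4-trimethyl-1,3-dioxolan-4-yl]ethyl methanesulfonate (aldol mesylate, C11 epimers) | CC1(C)OC[C@](C)(O1)CC(OS(C)(=O)=O)[C@@H]2[C@]3(C)CC[C@@H](Br)C(C)(C)[C@H]3CCC2=O | intermediate
22 | (1Z,4aS,6R,8aR)-6-bromo-5,5,8a-trimethyl-1-{2-[(4R)-2,2,4-trimethyl-1,3-dioxolan-4-yl]ethylidene}octahydronaphthalen-2(1H)-one | CC1(C)OC[C@](C)(O1)C/C=C2/[C@]3(C)CC[C@@H](Br)C(C)(C)[C@H]3CCC2=O | intermediate
23 | (1Z,2R,4aS,6R,8aR)-6-bromo-2,5,5,8a-tetramethyl-1-{2-[(4R)-2,2,4-trimethyl-1,3-dioxolan-4-yl]ethylidene}decahydronaphthalen-2-ol | CC1(C)OC[C@](C)(O1)C/C=C2/[C@]3(C)CC[C@@H](Br)C(C)(C)[C@H]3CC[C@@]2(C)O | intermediate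
24 | (1R,2R,4aS,6R,8aR)-6-bromo-2,5,5,8a-tetramethyl-1-{2-[(4R)-2,2,4-trimethyl-1,3-dioxolan-4-yl]ethyl}decahydronaphthalen-2-ol | CC1(C)OC[C@](C)(O1)CC[C@@H]2[C@]3(C)CC[C@@H](Br)C(C)(C)[C@H]3CC[C@@]2(C)O | intermediate
25 | (2R)-4-[(1R,2R,4aS,6R,8aR)-6-bromo-2-hydroxy-2,5,5,8a-tetramethyldecahydronaphthalen-1-yl]-2-methylbutane-1,2-diol | OC[C@](C)(O)CC[C@@H]1[C@]2(C)CC[C@@H](Br)C(C)(C)[C@H]2CC[C@@]1(C)O | intermediate
26 | (2R)-4-[(1R,2R,4aS,6R,8aR)-6-bromo-2-hydroxy-2,5,5,8a-tetramethyldecahydronaphthalen-1-yl]-2-hydroxy-2-methylbutanal | O=C[C@](C)(O)CC[C@@H]1[C@]2(C)CC[C@@H](Br)C(C)(C)[C@H]2CC[C@@]1(C)O | intermediate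
27 | (1R,2R,4aS,6R,8aR)-6-bromo-1-[(3R)-3-hydroxy-3-methylpent-4-en-1-yl]-2,5,5,8a-tetramethyldecahydronaphthalen-2-ol | C=C[C@](C)(O)CC[C@@H]1[C@]2(C)CC[C@@H](Br)C(C)(C)[C@H]2CC[C@@]1(C)O | target

**Totals and risk**

Total step count: 19. Longest linear sequence: 16 steps (steps 1–9 and 13–19); the side-chain branch (steps 10–12) joins at step 13.

The three steps most likely to fail:

Step 8 (key cycloaddition). What may go wrong: cycloaddition too slow at the congested C5–C10 bond, so that intermolecular addition of the silyl enol ether to the activated aldehyde competes, or insufficient endo and facial control by the catalyst. The fallback replaces catalyst control by auxiliary control and sets out from enone 10. Cross-metathesis with (4R)-3-acryloyl-4-benzyl-1,3-oxazolidin-2-one (second-generation Hoveyda–Grubbs catalyst) would give (4R)-4-benzyl-3-[(2E,5R,8E)-5-bromo-4,4,8-trimethyl-10-oxoundeca-2,8-dienoyl]-1,3-oxazolidin-2-one F1. Silylation as in step 7 would give (4R)-4-benzyl-3-[(2E,5R,8E)-5-bromo-4,4,8-trimethyl-10-{[tri(propan-2-yl)silyl]oxy}undeca-2,8,10-trienoyl]-1,3-oxazolidin-2-one F2. Me2AlCl (1.4 equiv, CH2Cl2, −30 °C) would then trigger the intramolecular Diels–Alder reaction of the chelated s-cis N-enoyl oxazolidinone, in which the benzyl group of the (R)-auxiliary leaves the Re face of C5 open and the endo mode again gives the trans ring fusion. This would give (4R)-4-benzyl-3-{[(1R,4aR,7R,8aS)-7-bromo-4a,8,8-trimethyl-3-{[tri(propan-2-yl)silyl]oxy}-1,2,4a,5,6,7,8,8a-octahydronaphthalen-1-yl]carbonyl}-1,3-oxazolidin-2-one F3. LiBH4 (THF, MeOH, 0 °C) would remove the auxiliary and give [(1R,4aR,7R,8aS)-7-bromo-4a,8,8-trimethyl-3-{[tri(propan-2-yl)silyl]oxy}-1,2,4a,5,6,7,8,8a-octahydronaphthalen-1-yl]methanol F4, and Dess–Martin oxidation comes back to the route at aldehyde 14.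

Step 4 (alkylation beside the bromide). What may go wrong: attack of the organolithium at bromine or at H3 with elimination across C2–C3, or bromine participation during the displacement, instead of clean SN2 at C2. The fallback replaces sp3 alkylation by olefination, conjugate reduction and one-carbon homologation, and sets out from bromo aldehyde 3, which is then not reduced. Wittig reaction with (triphenylphosphoranylidene)acetaldehyde would give (2E,4R)-4-bromo-5,5-dimethylhepta-2,6-dienal F5. Organocatalytic transfer hydrogenation (Hantzsch ester, dibenzylammonium trifluoroacetate) would reduce only the conjugated C=C bond and give (4R)-4-bromo-5,5-dimethylhept-6-enal F6. Seyferth–Gilbert homologation with the Ohira–Bestmann reagent (K2CO3, MeOH) comes back to the route at alkyne 8.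

Step 9 (decarbonylation). What may go wrong: slow decarbonylation of the hindered secondary aldehyde, with β-hydride elimination to ring alkenes or thermal loss of the silyl enol ether at the temperature needed. The fallback replaces metal-mediated CO extrusion by oxidation and radical decarboxylation, and sets out from aldehyde 14. Oxidation with Ag2O (aq. NaOH, EtOH) would give (1R,4aR,7R,8aS)-7-bromo-4a,8,8-trimethyl-3-{[tri(propan-2-yl)silyl]oxy}-1,2,4a,5,6,7,8,8a-octahydronaphthalene-1-carboxylic acid F7. Coupling with N-hydroxypyridine-2-thione (DCC) would give 2-thioxopyridin-1(2H)-yl (1R,4aR,7R,8aS)-7-bromo-4a,8,8-trimethyl-3-{[tri(propan-2-yl)silyl]oxy}-1,2,4a,5,6,7,8,8a-octahydronaphthalene-1-carboxylate F8. Barton decarboxylation (visible light, t-BuSH, benzene) comes back to the route at silyl enol ether 15.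

**Further compounds**

F1 | step 8 | (4R)-4-benzyl-3-[(2E,5R,8E)-5-bromo-4,4,8-trimethyl-10-oxoundeca-2,8-dienoyl]-1,3-oxazolidin-2-one | O=C(/C=C/C(C)(C)[C@H](Br)CC/C(C)=C/C(C)=O)N1[C@H](Cc2ccccc2)COC1=O
F2 | step 8 | (4R)-4-benzyl-3-[(2E,5R,8E)-5-bromo-4,4,8-trimethyl-10-{[tri(propan-2-yl)silyl]oxy}undeca-2,8,10-trienoyl]-1,3-oxazolidin-2-one | O=C(/C=C/C(C)(C)[C@H](Br)CC/C(C)=C/C(=C)O[Si](C(C)C)(C(C)C)C(C)C)N1[C@H](Cc2ccccc2)COC1=O
F3 | step 8 | (4R)-4-benzyl-3-{[(1R,4aR,7R,8aS)-7-bromo-4a,8,8-trimethyl-3-{[tri(propan-2-yl)silyl]oxy}-1,2,4a,5,6,7,8,8a-octahydronaphthalen-1-yl]carbonyl}-1,3-oxazolidin-2-one | CC(C)[Si](C(C)C)(C(C)C)OC1=C[C@]2(C)CC[C@@H](Br)C(C)(C)[C@H]2[C@H](C(=O)N3[C@H](Cc4ccccc4)COC3=O)C1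
F4 | step 8 | [(1R,4aR,7R,8aS)-7-bromo-4a,8,8-trimethyl-3-{[tri(propan-2-yl)silyl]oxy}-1,2,4a,5,6,7,8,8a-octahydronaphthalen-1-yl]methanol | CC(C)[Si](C(C)C)(C(C)C)OC1=C[C@]2(C)CC[C@@H](Br)C(C)(C)[C@H]2[C@H](CO)C1
F5 | step 4 | (2E,4R)-4-bromo-5,5-dimethylhepta-2,6-dienal | O=C/C=C/[C@@H](Br)C(C)(C)C=C
F6 | step 4 | (4R)-4-bromo-5,5-dimethylhept-6-enal | O=CCC[C@@H](Br)C(C)(C)C=C
F7 | step 9 | (1R,4aR,7R,8aS)-7-bromo-4a,8,8-trimethyl-3-{[tri(propan-2-yl)silyl]oxy}-1,2,4a,5,6,7,8,8a-octahydronaphthalene-1-carboxylic acid | CC(C)[Si](C(C)C)(C(C)C)OC1=C[C@]2(C)CC[C@@H](Br)C(C)(C)[C@H]2[C@H](C(=O)O)C1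
F8 | step 9 | 2-thioxopyridin-1(2H)-yl (1R,4aR,7R,8aS)-7-bromo-4a,8,8-trimethyl-3-{[tri(propan-2-yl)silyl]oxy}-1,2,4a,5,6,7,8,8a-octahydronaphthalene-1-carboxylate | CC(C)[Si](C(C)C)(C(C)C)OC1=C[C@]2(C)CC[C@@H](Br)C(C)(C)[C@H]2[C@H](C(=O)ON3C=CC=CC3=S)C1
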